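## Analysis of the target

Target 24 is a 1,2-dioxane (ring atoms O1, O2, C3, C4, C5, C6) and this six-membered cyclic peroxide is its only ring. C3 is a CH that carries the CH2CO2H arm. C6 is a peroxyketal carbon that carries OMe and an (E)-hexadec-6-en-4-yn-1-yl chain.

The two stereocentres are (3S) and (6R), with OMe and the acetic acid arm cis on the ring. In the chair this puts the arm and the long chain equatorial and OMe axial, so the C6 configuration is the thermodynamically preferred ketal epimer (anomeric effect) and can be corrected by acid. C3 cannot be corrected once made and carries the absolute configuration.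

The sensitive groups are:
- the O–O bond (reductants, low-valent metals, phosphines);
- the peroxyketal (ionised by acid);
- the β-peroxy ester or acid (base can open the ring by E1cB, or remove the C3 hydrogen in a Kornblum–DeLaMare fragmentation);
- the conjugated enyne (electrophiles, radicals, hydrometalation).

The difficulty is that few reactions build a peroxide ring while forming C–C bonds, and that C3, a carbon bonded to peroxide oxygen, must be set absolutely.

The strategy rests on two polar units. O1–O2–C3 is a peroxide on an aldehyde-level carbon, that is, a silylperoxy acetal that already carries the ester arm. C4–C5–C6 with its OMe is the homoenolate of a ketal, that is, a 1-methoxycyclopropane whose donor carbon is C6. Joining C3–C4 and C6–O1 closes the ring.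

The enyne is split at its sp–sp2 bond, so that only a silyl-capped alkyne passes through the cationic ring-forming step.

## Retrosynthetic reasoning

**Acid to ester (24 to 22).** The acid is unmasked last from methyl ester 22. A free acid would interfere with the organometallic and cationic steps, and the ester is the oxidation level at which the C3 arm enters. The forward saponification has to spare the peroxide and the ketal.

**Enyne (22 to 18 + 21).** The C(sp)–C(sp2) bond between C5' and C6' of the chain is cut, leading to terminal alkyne 18 and (E)-iodoalkene 21 (Sonogashira coupling). Cutting here keeps the conjugated enyne, the best π-nucleophile of the molecule, out of the cationic annulation. It also makes the route convergent. The (E) geometry is fixed beforehand by hydrozirconation–iodination of 19.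

**Alkyne cap (18 to 17).** The C–Si bond is cut. The silyl cap protects the alkyne during the titanium-mediated and cationic steps and comes off by mild alcoholysis.

**Ring (17 to 4 + 13).** This is the central disconnection: C3–C4 and C6–O1 are cut.
- Silylperoxy acetal 4 supplies O1–O2–C3 with the ester arm; on ionisation it is the cation 14.
- Methoxycyclopropane 13 supplies C4–C5–C6 with the OMe and the alkyne chain.
- Both bonds are polar and form in sequence: attack of the strained σ bond on 14 gives 15, and capture of 15 by the silylperoxy oxygen gives the ring.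
- Nothing else in the molecule offers a cut that makes the ring, two skeletal bonds and both stereocentres from two small achiral fragments.
- The forward step has to control the face of 14 (C3). C6 is left to equilibration through 16.

**Cyclopropane (13 to 11 to 9 to 8 to 5).** The O–CH3 bond is cut first (O-methylation of cyclopropanol 11). Then the two ring bonds to the carbinol carbon are cut (Kulinkovich cyclopropanation of ester 9), so that the ester carbon of 9 becomes C6. Ester 9 comes from 5 by C-silylation (through 6 and 7 to acid 8) and Fischer esterification.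

**Silylperoxy acetal (4 to 3 to 1).** The O–Si bond is cut, then the hydroperoxy acetal 3 is traced to the symmetrical alkene 1. Ozonolysis in the alcohol that supplies the methoxy group gives 3 through carbonyl oxide 2. Because 1 is symmetrical, the direction of fragmentation is immaterial, and the ester arm is present from the start.

**Iodoalkene (21 to 19).** The C–I bond is cut. Syn hydrozirconation of 19 through 20 and iodinolysis give the (E)-iodide.

## Alternatives that were turned down

**Alternative 1:** Baeyer–Villiger route through a bridged lactone.
- **Disconnection.** The OMe position at C6 and the acid arm are folded into one lactone bridge. The lactone oxygen is then removed, leading back to the bicyclic endoperoxide ketone A2 (4-[5-(trimethylsilyl)pent-4-yn-1-yl]-2,3-dioxabicyclo[2.2.2]octan-5-one). A2 would come from singlet-oxygen addition to the silyl dienol ether A1 (2-(tert-butyldimethylsilyloxy)-1-[5-(trimethylsilyl)pent-4-yn-1-yl]cyclohexa-1,3-diene) and enol ether hydrolysis.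
- **Forward key step.** Buffered mCPBA oxidises A2. The peroxy-bearing bridgehead migrates from carbon to oxygen and gives the bridged lactone A3 (1-[5-(trimethylsilyl)pent-4-yn-1-yl]-2,6,7-trioxabicyclo[3.2.2]nonan-3-one). Acid methanolysis would then release the acid and install OMe.
- **For.** The bicycle locks the C6 oxygen and the C3 CH2 on one face, which is the cis relation of the target. The tertiary, oxygen-substituted bridgehead is the better migrating group. One functional group holds both the acid and the C6–O bond.
- **Against.** A2 has an enolisable CH2 whose β-carbon carries a peroxide oxygen, so even weak base can open the peroxide. A3 is an acyloxy peroxyketal and should be very labile. A1 is achiral and the cycloaddition has no controlling element, so A2 is racemic and a resolution is unavoidable.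
- **Comparison.** It is stronger on relative configuration, but the chosen route gets that from thermodynamics. It is weaker on absolute configuration and no shorter. The chosen annulation is convergent and offers a catalytic handle on C3.

**Alternative 2:** auxiliary-directed singlet-oxygen [4+2].
- **Disconnection.** Both C–O bonds of the ring (C3–O2 and C6–O1) are cut, leading to the dienol ether A4 ((3E,5Z)-deca-3,5-diene with tert-butyldiphenylsilyloxy at C1, a trans-2-phenylcyclohexyloxy auxiliary at C6 and 4-methoxybenzyloxy at C10).
- **Forward key step.** Singlet oxygen (O2, tetraphenylporphyrin, light) adds suprafacially to the diene termini. It gives the 3,6-dihydro-1,2-dioxine A5, with C3 as in the target and the auxiliary as a temporary C6 ketal.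
- **For.** The cycloaddition is a classical peroxide-forming reaction that makes both C–O bonds at once. On this point of precedent it is stronger than the chosen key step.
- **Against.**
  - The C6 terminus of A4 is fully substituted, so one group must sit inside the s-cis diene; this slows the [4+2].
  - Electron-rich enol ethers divert singlet oxygen to [2+2] and ene pathways.
  - The auxiliary sits on oxygen at C6 and must induce at C3, across the diene.
  - After A5 a long series of steps must be run on a peroxide: alkene reduction, exchange of the auxiliary for OMe, two deprotections, alkyne homologation, coupling, and two oxidations to the acid.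
- **Comparison.** The chosen route needs three steps after ring formation and carries the arm at the ester level from the start.

**Alternative 3:** hydroperoxide unmasking and peroxyketal closure.
- **Disconnection.** Only C6–O1 and C6–OMe are cut, leading to the masked γ-hydroperoxy ketone A6 ((9S)-11-(tert-butyldiphenylsilyloxy)-9-[(2-methoxypropan-2-yl)peroxy]-1-(trimethylsilyl)undec-1-yn-6-one).
- **Forward key step.** TsOH in methanol with HC(OMe)3 frees the hydroperoxide, which adds to the ketone. The hemiketal is methylated to the (3S,6R)-dioxane A7, which carries a silyl-protected hydroxyethyl arm.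
- **For.** Every step has precedent. C3 comes from a carbinol of defined configuration by SN2 displacement with a peroxide nucleophile. C6 is set thermodynamically, as in the chosen route. On certainty and on absolute control at C3 this alternative is stronger.
- **Against.** Peroxide displacement at a secondary carbon is slow and competes with elimination. The chiral carbinol, its activation and the ketone unveiling make A6 a long linear target. The arm of A7 is at the alcohol level, so a deprotection and two oxidations must follow on the peroxide.
- **Comparison.** The chosen strategy offers about half the length, convergence, and the ester and OMe delivered by the fragments. The price is one unproven step.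

Key step: step 7

Assumption (remark on the chemistry): the catalyst of step 7 is a confined chiral imidodiphosphorimidate acid (IDPi: two 3,3'-diaryl-1,1'-binaphthyl-2,2'-diyl phosphoryl units joined through nitrogen, with N-triflyl groups). The enantiomer that leads to the (3S) series cannot be predicted and is to be fixed by a test run; the route is written for that enantiomer.

## Route

Step 1
Reactants: 1 dimethyl (E)-hex-3-enedioate
Product: 3 methyl 3-hydroperoxy-3-methoxypropanoate (racemic), via carbonyl oxide 2 (not isolated)
Conditions: O3, CH2Cl2–MeOH, −78 °C; N2 purge; no reductant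
Reagents that add atoms: ozone, [O-][O+]=O; methanol, CO
Why: Ozonolysis in methanol: the primary ozonide fragments to carbonyl oxide 2 and methyl 3-oxopropanoate, and methanol traps 2 as the α-methoxy hydroperoxide; 1 is symmetrical, so both directions of fragmentation give the same pair, and leaving out the reductant keeps the O–O bond.

Step 2
Reactants: 3 methyl 3-hydroperoxy-3-methoxypropanoate
Product: 4 methyl 3-methoxy-3-[(triethylsilyl)peroxy]propanoate (racemic)
Conditions: Et3SiCl, imidazole, DMF, 0 °C
Reagents that add atoms: chlorotriethylsilane, CC[Si](CC)(CC)Cl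
Why: O-Silylation of a hydroperoxide with a silyl chloride and imidazole; the mild base should not remove the hydrogen on the peroxy carbon (Kornblum–DeLaMare-type dehydration to the ester), and the acetal centre is racemic without consequence because it is ionised in step 7.

Step 3
Reactants: 5 hex-5-ynoic acid
Product: 8 6-(trimethylsilyl)hex-5-ynoic acid, via dilithium salt 6 (not isolated), via bis-silylated ester 7 (not isolated)
Conditions: n-BuLi (2.2 equiv), THF, −78 °C; Me3SiCl, −78 °C to rt; 1 M HCl
Reagents that add atoms: chlorotrimethylsilane, C[Si](C)(C)Cl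
Why: Two equivalents of n-BuLi give the carboxylate–acetylide 6, which is silylated on oxygen and carbon to 7; the acidic work-up hydrolyses the silyl ester and leaves the C(sp)–Si bond.

Step 4
Reactants: 8 6-(trimethylsilyl)hex-5-ynoic acid
Product: 9 methyl 6-(trimethylsilyl)hex-5-ynoate
Conditions: MeOH, H2SO4 (cat.), rt
Reagents that add atoms: methanol, CO
Why: Fischer esterification; the alkynylsilane is stable to catalytic acid in methanol.

Step 5
Reactants: 9 methyl 6-(trimethylsilyl)hex-5-ynoate
Product: 11 1-[5-(trimethylsilyl)pent-4-yn-1-yl]cyclopropan-1-ol, via magnesium cyclopropoxide 10 (not isolated)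
Conditions: EtMgBr (2.6 equiv, slow addition), Ti(OiPr)4 (0.3 equiv), THF, 0 °C to rt; aq. NH4Cl
Reagents that add atoms: ethylmagnesium bromide, CC[Mg]Br
Why: Kulinkovich cyclopropanation: EtMgBr and Ti(OiPr)4 form a titanacyclopropane that acts as a 1,2-dicarbanion towards the ester, whose carbonyl carbon becomes the carbinol carbon; the silyl cap and the slow Grignard addition should keep the internal alkyne from competing for the low-valent titanium.

Step 6
Reactants: 11 1-[5-(trimethylsilyl)pent-4-yn-1-yl]cyclopropan-1-ol
Product: 13 1-methoxy-1-[5-(trimethylsilyl)pent-4-yn-1-yl]cyclopropane, via sodium cyclopropoxide 12 (not isolated)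
Conditions: NaH, MeI, THF–DMF, 0 °C to rt
Reagents that add atoms: iodomethane, CI
Why: Williamson etherification of the tertiary cyclopropanol through alkoxide 12; in an aprotic medium the cyclopropoxide has no proton source for ring opening to the ethyl ketone and is trapped on oxygen by MeI.

Step 7
Reactants: 4 methyl 3-methoxy-3-[(triethylsilyl)peroxy]propanoate; 13 1-methoxy-1-[5-(trimethylsilyl)pent-4-yn-1-yl]cyclopropane
Product: 17 methyl 2-[(3S,6R)-6-methoxy-6-[5-(trimethylsilyl)pent-4-yn-1-yl]-1,2-dioxan-3-yl]acetate, via silylperoxycarbenium ion 14 (not isolated), via oxocarbenium ion 15 (not isolated), via C6-epimeric peroxyketal 16 (not isolated)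
Conditions: 4 (1.5 equiv), chiral IDPi acid (5 mol%), CH2Cl2, −78 °C, 13 added slowly; then MeOH, TsOH (10 mol%), −78 to 20 °C
Reagents that add atoms: methanol, CO (its methoxy group can exchange with the C6 methoxy group during the equilibration)
Why: Proposed new method: the chiral acid HX* (after the first turnover its silylated form Et3Si–X*) removes the methoxy group of 4 and leaves the silylperoxycarbenium ion 14 paired with X*−; the C1–C2 σ bond of 13, raised in energy by the geminal methoxy group, attacks C3 of 14 through its CH2 corner, which forms C3–C4 and opens the strained ring to the O-methyl oxocarbenium ion 15 at C6. The silylated peroxy oxygen then adds to C6 in a 6-exo-trig closure (the C=O+ bond stays outside the new ring), the Et3Si group passes to X*−, and the catalyst is regenerated with Et3SiOMe as the only by-product. The closest known reaction types are the SnCl4-mediated [3+2] annulation of triethylsilylperoxycarbenium ions with alkenes to 1,2-dioxolanes, the electrophilic ring opening of alkoxy- and siloxycyclopropanes as homoenolate equivalents, and chiral-anion (silylium imidodiphosphorimidate) catalysis of additions to oxocarbenium ions made from acetals; here the cyclopropane takes the place of the alkene and adds one ring atom. C3 is set under kinetic control by the confined chiral anion, which has to shield one face of the planar cation 14, so that the (3S) series should result with the appropriate catalyst enantiomer. C6 is formed without control as the epimer pair 16 and is then set thermodynamically in the same flask: TsOH in methanol reionises the peroxyketal and collects it in the chair with axial OMe (anomeric effect) and both carbon substituents equatorial, which is the (6R) isomer 17 with OMe cis to the C3 arm. The step needs cleavage of a C1–CH2 bond of the cyclopropane and not of the distal CH2–CH2 bond, which the donor OMe secures because only that cleavage gives a stabilised cation and both C1–CH2 bonds are equivalent; it also needs the cyclopropane to outcompete the silylalkyne and the ester as nucleophiles, which ring strain and the oxygen donor should secure, since the alkyne could reach C6 of 15 only through a strained or unstabilised vinyl cation. Finally it needs ionisation of 4 in preference to the more substituted product ketal, for which 4 is kept in excess, 13 is added slowly and the temperature is held at −78 °C.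

Step 8
Reactants: 17 methyl 2-[(3S,6R)-6-methoxy-6-[5-(trimethylsilyl)pent-4-yn-1-yl]-1,2-dioxan-3-yl]acetate
Product: 18 methyl 2-[(3S,6R)-6-methoxy-6-(pent-4-yn-1-yl)-1,2-dioxan-3-yl]acetate
Conditions: K2CO3 (0.2 equiv), MeOH, 0 °C
Reagents that add atoms: none
Why: Methanolysis of the C(sp)–Si bond with catalytic carbonate; the peroxyketal is stable to base, and any base-induced opening and reclosure next to the ester would give a separable C3 diastereomer and not the enantiomer, because C6 is fixed under basic conditions.

Step 9
Reactants: 19 undec-1-yne
Product: 21 (E)-1-iodoundec-1-ene, via alkenylzirconocene chloride 20 (not isolated)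
Conditions: Cp2Zr(H)Cl, CH2Cl2, rt; I2, 0 °C
Reagents that add atoms: iodine, II
Why: Hydrozirconation adds Zr–H syn across the terminal alkyne with zirconium on the terminal carbon to give 20; iodinolysis of the C–Zr bond proceeds with retention, so the (E)-iodoalkene should result.

Step 10
Reactants: 18 methyl 2-[(3S,6R)-6-methoxy-6-(pent-4-yn-1-yl)-1,2-dioxan-3-yl]acetate; 21 (E)-1-iodoundec-1-ene
Product: 22 methyl 2-[(3S,6R)-6-[(E)-hexadec-6-en-4-yn-1-yl]-6-methoxy-1,2-dioxan-3-yl]acetate
Conditions: Pd(PPh3)4 (5 mol%), CuI (10 mol%), iPr2NH, THF (degassed), 0 °C to rt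
Reagents that add atoms: none
Why: Sonogashira coupling of a terminal alkyne with an (E)-alkenyl iodide proceeds at or below room temperature with retention of the alkene geometry; oxidative addition to the alkenyl iodide is fast, so zerovalent palladium and monovalent copper should be engaged in the coupling and not in reduction of the dialkyl peroxide, and such couplings on preformed 1,2-dioxanes are known.

Step 11
Reactants: 22 methyl 2-[(3S,6R)-6-[(E)-hexadec-6-en-4-yn-1-yl]-6-methoxy-1,2-dioxan-3-yl]acetate
Product: 24 2-[(3S,6R)-6-[(E)-hexadec-6-en-4-yn-1-yl]-6-methoxy-1,2-dioxan-3-yl]acetic acid, via lithium carboxylate 23 (not isolated)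
Conditions: LiOH, THF–H2O, 0 °C; 0.5 M HCl to pH 4, 0 °C
Reagents that add atoms: lithium hydroxide, [Li+].[OH-]
Why: Saponification of the methyl ester through carboxylate 23; once the carboxylate has formed, the hydrogens next to it are no longer acidic enough for E1cB opening of the peroxide, and acidification only to pH 4 in the cold should spare the methoxy peroxyketal.

## Compound list

1 | dimethyl (E)-hex-3-enedioate | COC(=O)C/C=C/CC(=O)OC | starting material
2 | methyl 3-oxopropanoate O-oxide (carbonyl oxide) | COC(=O)CC=[O+][O-] | intermediate
3 | methyl 3-hydroperoxy-3-methoxypropanoate (racemic) | COC(OO)CC(=O)OC | intermediate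
4 | methyl 3-methoxy-3-[(triethylsilyl)peroxy]propanoate (racemic) | CC[Si](CC)(CC)OOC(OC)CC(=O)OC | intermediate
5 | hex-5-ynoic acid | OC(=O)CCCC#C | starting material
6 | lithium 6-lithiohex-5-ynoate | [Li]C#CCCCC(=O)O[Li] | intermediate
7 | trimethylsilyl 6-(trimethylsilyl)hex-5-ynoate | C[Si](C)(C)C#CCCCC(=O)O[Si](C)(C)C | intermediate
8 | 6-(trimethylsilyl)hex-5-ynoic acid | C[Si](C)(C)C#CCCCC(=O)O | intermediate
9 | methyl 6-(trimethylsilyl)hex-5-ynoate | COC(=O)CCCC#C[Si](C)(C)C | intermediate
10 | bromomagnesium 1-[5-(trimethylsilyl)pent-4-yn-1-yl]cyclopropan-1-olate | C[Si](C)(C)C#CCCCC1(O[Mg]Br)CC1 | intermediate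
11 | 1-[5-(trimethylsilyl)pent-4-yn-1-yl]cyclopropan-1-ol | C[Si](C)(C)C#CCCCC1(O)CC1 | intermediate
12 | sodium 1-[5-(trimethylsilyl)pent-4-yn-1-yl]cyclopropan-1-olate | C[Si](C)(C)C#CCCCC1([O-])CC1.[Na+] | intermediate
13 | 1-methoxy-1-[5-(trimethylsilyl)pent-4-yn-1-yl]cyclopropane | COC1(CCCC#C[Si](C)(C)C)CC1 | intermediate
14 | (3-methoxy-3-oxopropylidene)(triethylsilyloxy)oxonium (silylperoxycarbenium ion, paired with the chiral anion) | CC[Si](CC)(CC)O[O+]=CCC(=O)OC | intermediate
15 | O-methyl oxocarbenium ion at C6 with the (3S)-triethylsilylperoxy centre | C[O+]=C(CCCC#C[Si](C)(C)C)CC[C@@H](CC(=O)OC)OO[Si](CC)(CC)CC | intermediate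
16 | methyl 2-[(3S)-6-methoxy-6-[5-(trimethylsilyl)pent-4-yn-1-yl]-1,2-dioxan-3-yl]acetate, mixture of C6 epimers | C[Si](C)(C)C#CCCCC1(OC)CC[C@@H](CC(=O)OC)OO1 | intermediate
17 | methyl 2-[(3S,6R)-6-methoxy-6-[5-(trimethylsilyl)pent-4-yn-1-yl]-1,2-dioxan-3-yl]acetate | C[Si](C)(C)C#CCCC[C@]1(OC)CC[C@@H](CC(=O)OC)OO1 | intermediate
18 | methyl 2-[(3S,6R)-6-methoxy-6-(pent-4-yn-1-yl)-1,2-dioxan-3-yl]acetate | C#CCCC[C@]1(OC)CC[C@@H](CC(=O)OC)OO1 | intermediate
19 | undec-1-yne | CCCCCCCCCC#C | starting material
20 | chlorobis(cyclopentadienyl)[(E)-undec-1-en-1-yl]zirconium | CCCCCCCCC/C=C/[Zr+2]Cl.[CH-]1C=CC=C1.[CH-]1C=CC=C1 | intermediate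
21 | (E)-1-iodoundec-1-ene | CCCCCCCCC/C=C/I | intermediate
22 | methyl 2-[(3S,6R)-6-[(E)-hexadec-6-en-4-yn-1-yl]-6-methoxy-1,2-dioxan-3-yl]acetate | CCCCCCCCC/C=C/C#CCCC[C@]1(OC)CC[C@@H](CC(=O)OC)OO1 | intermediate
23 | lithium 2-[(3S,6R)-6-[(E)-hexadec-6-en-4-yn-1-yl]-6-methoxy-1,2-dioxan-3-yl]acetate | CCCCCCCCC/C=C/C#CCCC[C@]1(OC)CC[C@@H](CC(=O)[O-])OO1.[Li+] | intermediate
24 | 2-[(3S,6R)-6-[(E)-hexadec-6-en-4-yn-1-yl]-6-methoxy-1,2-dioxan-3-yl]acetic acid | CCCCCCCCC/C=C/C#CCCC[C@]1(OC)CC[C@@H](CC(=O)O)OO1 | target

## Step count and least certain steps

Total: 11 steps. Longest linear sequence: 8 steps (steps 3, 4, 5, 6, 7, 8, 10 and 11, from 5 to 24).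

**Step 7 (key step, new method).**
- What may go wrong: cation 14 or 15 may lose a proton faster than it is captured; the acid may open the cyclopropane by protonation; the product ketal may reionise and react with a second cyclopropane; the chiral anion may discriminate poorly between the faces of 14, which would erode the enantiomeric purity at C3.
- Why: no cyclopropane has been shown to intercept a peroxycarbenium ion, and the ion pair is far from any tested case.
- Fallback (known chemistry only): it sets out from acid 8 and comes back at 17.
  - Acid 8 is converted with (COCl)2 into 6-(trimethylsilyl)hex-5-ynoyl chloride F1.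
  - Fe(acac)3-catalysed coupling with but-3-enylmagnesium bromide gives 10-(trimethylsilyl)dec-1-en-9-yn-5-one F2.
  - Wittig methylenation gives trimethyl(6-methylidenedec-9-en-1-yn-1-yl)silane F3.
  - Cross-metathesis of the monosubstituted alkene with methyl acrylate (second-generation Hoveyda–Grubbs catalyst) gives methyl (E)-6-methylidene-11-(trimethylsilyl)undec-2-en-10-ynoate F4.
  - Ozonolysis in CH2Cl2–MeOH, selective for the electron-rich 1,1-disubstituted alkene, gives methyl (E)-6-hydroperoxy-6-methoxy-11-(trimethylsilyl)undec-2-en-10-ynoate F5.
  - Et2NH in CF3CH2OH induces intramolecular conjugate addition of the hydroperoxide to the enoate (6-exo-trig) and gives methyl 2-[6-methoxy-6-[5-(trimethylsilyl)pent-4-yn-1-yl]-1,2-dioxan-3-yl]acetate F6 as a racemic diastereomer mixture.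
  - Equilibration with TsOH in methanol, as in step 7, converts F6 into the racemate of 17, that is, 17 together with methyl 2-[(3R,6S)-6-methoxy-6-[5-(trimethylsilyl)pent-4-yn-1-yl]-1,2-dioxan-3-yl]acetate F7.
  - Preparative HPLC on a chiral stationary phase then delivers 17.

**Step 5.**
- What may go wrong: ligand exchange of the titanacyclopropane with the tethered alkyne, followed by reductive coupling, would consume ester and catalyst.
- Why: low-valent titanium alkoxides complex internal alkynes, and the silyl cap may not slow this enough.
- Fallback: it sets out from ester 9 and comes back at 13, without any low-valent titanium.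
  - Ester 9 is converted with MeNH(OMe)·HCl and iPrMgCl into N-methoxy-N-methyl-6-(trimethylsilyl)hex-5-ynamide F8.
  - MeMgBr gives 7-(trimethylsilyl)hept-6-yn-2-one F9.
  - HC(OMe)3, MeOH and TsOH give (6,6-dimethoxyhept-1-yn-1-yl)trimethylsilane F10.
  - Me3SiOTf and iPr2NEt remove methanol towards the methyl group and give (6-methoxyhept-6-en-1-yn-1-yl)trimethylsilane F11.
  - Simmons–Smith cyclopropanation (Et2Zn, CH2I2) of this enol ether gives 13.

**Step 10.**
- What may go wrong: reductive cleavage of the O–O bond by zerovalent palladium, monovalent copper or free PPh3, or amine-induced fragmentation at the C3 hydrogen, may compete with the coupling.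
- Why: the peroxide is exposed to all three at once.
- Fallback: the coupling is moved ahead of ring formation; it sets out from 13 and comes back at 22.
  - K2CO3 in MeOH converts 13 into 1-methoxy-1-(pent-4-yn-1-yl)cyclopropane F12.
  - Sonogashira coupling with 21 gives 1-[(E)-hexadec-6-en-4-yn-1-yl]-1-methoxycyclopropane F13.
  - The annulation of step 7 with 4 gives methyl 2-[(3S)-6-[(E)-hexadec-6-en-4-yn-1-yl]-6-methoxy-1,2-dioxan-3-yl]acetate F14 as the C6-epimer mixture, which the acid–methanol stage converts into 22.
  - The price is that the enyne then has to survive the cationic step.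

**Step 1.**
- What may go wrong: the carbonyl oxide, which has acidic hydrogens next to the ester, may isomerise to a vinyl hydroperoxide and decompose; the hydroperoxide may recombine with the co-formed aldehyde on concentration, which would make the isolation lossy.
- Why: the ester activates the position next to the carbonyl oxide, and the aldehyde by-product is reactive.
- Fallback: it sets out from 1 and comes back at 3. Ozonolysis of 1 in MeOH, then Me2S and TsOH, gives methyl 3,3-dimethoxypropanoate F15 (also purchasable). Acid-catalysed exchange of one methoxy group with anhydrous H2O2 in Et2O, through the oxocarbenium ion, gives 3 without a carbonyl oxide and without the aldehyde.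

## Further compounds

F1 | step 7 | 6-(trimethylsilyl)hex-5-ynoyl chloride | C[Si](C)(C)C#CCCCC(=O)Cl
F2 | step 7 | 10-(trimethylsilyl)dec-1-en-9-yn-5-one | C=CCCC(=O)CCCC#C[Si](C)(C)C
F3 | step 7 | trimethyl(6-methylidenedec-9-en-1-yn-1-yl)silane | C=CCCC(=C)CCCC#C[Si](C)(C)C
F4 | step 7 | methyl (E)-6-methylidene-11-(trimethylsilyl)undec-2-en-10-ynoate | COC(=O)/C=C/CCC(=C)CCCC#C[Si](C)(C)C
F5 | step 7 | methyl (E)-6-hydroperoxy-6-methoxy-11-(trimethylsilyl)undec-2-en-10-ynoate (racemic) | COC(=O)/C=C/CCC(OC)(OO)CCCC#C[Si](C)(C)C
F6 | step 7 | methyl 2-[6-methoxy-6-[5-(trimethylsilyl)pent-4-yn-1-yl]-1,2-dioxan-3-yl]acetate, racemic diastereomer mixture | C[Si](C)(C)C#CCCCC1(OC)CCC(CC(=O)OC)OO1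
F7 | step 7 | methyl 2-[(3R,6S)-6-methoxy-6-[5-(trimethylsilyl)pent-4-yn-1-yl]-1,2-dioxan-3-yl]acetate (enantiomer of 17, formed with it as the racemate) | C[Si](C)(C)C#CCCC[C@@]1(OC)CC[C@H](CC(=O)OC)OO1
F8 | step 5 | N-methoxy-N-methyl-6-(trimethylsilyl)hex-5-ynamide | CON(C)C(=O)CCCC#C[Si](C)(C)C
F9 | step 5 | 7-(trimethylsilyl)hept-6-yn-2-one | CC(=O)CCCC#C[Si](C)(C)C
F10 | step 5 | (6,6-dimethoxyhept-1-yn-1-yl)trimethylsilane | COC(C)(OC)CCCC#C[Si](C)(C)C
F11 | step 5 | (6-methoxyhept-6-en-1-yn-1-yl)trimethylsilane | COC(=C)CCCC#C[Si](C)(C)C
F12 | step 10 | 1-methoxy-1-(pent-4-yn-1-yl)cyclopropane | COC1(CCCC#C)CC1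
F13 | step 10 | 1-[(E)-hexadec-6-en-4-yn-1-yl]-1-methoxycyclopropane | CCCCCCCCC/C=C/C#CCCCC1(OC)CC1
F14 | step 10 | methyl 2-[(3S)-6-[(E)-hexadec-6-en-4-yn-1-yl]-6-methoxy-1,2-dioxan-3-yl]acetate, mixture of C6 epimers | CCCCCCCCC/C=C/C#CCCCC1(OC)CC[C@@H](CC(=O)OC)OO1
F15 | step 1 | methyl 3,3-dimethoxypropanoate | COC(CC(=O)OC)OC
A1 | alternative 1 | 2-(tert-butyldimethylsilyloxy)-1-[5-(trimethylsilyl)pent-4-yn-1-yl]cyclohexa-1,3-diene | C[Si](C)(C)C#CCCCC1=C(O[Si](C)(C)C(C)(C)C)C=CCC1
A2 | alternative 1 | 4-[5-(trimethylsilyl)pent-4-yn-1-yl]-2,3-dioxabicyclo[2.2.2]octan-5-one, bridgeheads configured as C3 and C6 of 24 | C[Si](C)(C)C#CCCC[C@]1(C(=O)C2)CC[C@@H]2OO1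
A3 | alternative 1 | 1-[5-(trimethylsilyl)pent-4-yn-1-yl]-2,6,7-trioxabicyclo[3.2.2]nonan-3-one, bridgeheads configured as C6 and C3 of 24 | C[Si](C)(C)C#CCCC[C@]1(OC(=O)C2)CC[C@@H]2OO1
A4 | alternative 2 | (3E,5Z)-1-(tert-butyldiphenylsilyloxy)-10-(4-methoxybenzyloxy)-6-(trans-2-phenylcyclohexyloxy)deca-3,5-diene, single enantiomer of the auxiliary | COc1ccc(COCCCC/C(O[C@@H]2CCCC[C@H]2c2ccccc2)=C/C=C/CCO[Si](c2ccccc2)(c2ccccc2)C(C)(C)C)cc1
A5 | alternative 2 | 3,6-dihydro-1,2-dioxine with 2-(tert-butyldiphenylsilyloxy)ethyl at C3 (configured as in 24) and, at C6, the trans-2-phenylcyclohexyloxy auxiliary and a 4-(4-methoxybenzyloxy)butyl chain | COc1ccc(COCCCC[C@@]2(O[C@@H]3CCCC[C@H]3c3ccccc3)C=C[C@@H](CCO[Si](c3ccccc3)(c3ccccc3)C(C)(C)C)OO2)cc1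
A6 | alternative 3 | (9S)-11-(tert-butyldiphenylsilyloxy)-9-[(2-methoxypropan-2-yl)peroxy]-1-(trimethylsilyl)undec-1-yn-6-one | C[Si](C)(C)C#CCCCC(=O)CC[C@@H](CCO[Si](c1ccccc1)(c1ccccc1)C(C)(C)C)OOC(C)(C)OC
A7 | alternative 3 | (3S,6R)-3-[2-(tert-butyldiphenylsilyloxy)ethyl]-6-methoxy-6-[5-(trimethylsilyl)pent-4-yn-1-yl]-1,2-dioxane | C[Si](C)(C)C#CCCC[C@]1(OC)CC[C@@H](CCO[Si](c2ccccc2)(c2ccccc2)C(C)(C)C)OO1
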